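2.13 to one: that is how the noon run ended after 50.0 h, with 68% of the charge as target, 0% as substrate and the rest elsewhere. Target over that rest I call the end odds, a selectivity factor in fractions of the charge.

| flask | substrate | free catalyst | remark | time |
|---|---|---|---|---|
| dawn | 0.10 M | 0.041 mol% | run made earlier |  |
| winter | 0.10 M | 0.33 mol% | run made earlier |  |
| noon | 0.074 M | 0.1 mol% | run made earlier |  |
| red | 0.030 M | 0.3 mol% |  | 2.0 d |
| teal | 0.030 M | 0.05 mol% |  | 2.0 d |
| grey | 0.15 M | 0.4 mol% |  | 2.0 d |
| amber | 0.10 M | 0.1 mol% |  | 2.0 d |

| run | time / h | target / % | substrate / % |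
|---|---|---|---|
| dawn | 4.00 | 18 | 49 |
| dawn | 8.00 | 28 | 26 |
| dawn | 20.0 | 44 | 4 |
| dawn | 50.0 | 48 | 2 |
| winter | 12.0 | 82 | 0 |
| winter | 25.0 | 86 | 0 |
| winter | 40.0 | 82 | 1 |
| winter | 50.0 | 84 | 0 |
| noon | 4.00 | 32 | 41 |
| noon | 8.00 | 51 | 20 |
| noon | 20.0 | 67 | 3 |
| noon | 50.0 | 68 | 0 |

(scatter of a reading: 1.5 percentage points)

* ranking by amount of target, in percent of the substrate charged, from high to low, at 2.0 d (red / teal / grey / amber)
* the same order at 2.5 h (red / teal / grey / amber)
* the amount of target, in percent of the substrate charged of the flask you put first, at 2.0 d
* the amount of target, in percent of the substrate charged of the flask you put last, at 2.0 d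

- the earlier runs were read with a standard deviation of 1.5 percentage points

**Why odds and not the yield?** The winter run reads 82% target with 0% substrate at 12.0 h and 84% target at 50.0 h, so in that run the later readings differ by about their scatter. What stays on the board is how the charge was split.

**Do the odds follow the loading?** Roughly. Scaled to noon's loading, the dawn run gives 2.25 and the winter run 1.59. These two share a substrate charge, so that spread is the error of the rule at that charge.

**Then red and teal?** This is my own reckoning, and it carries the rule untested from noon's substrate charge to a lower one. Noon's odds scaled to red's loading are 6.38, a share of 86.4% target. Scaled to teal's loading they are 1.06, a share of 51.5%.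

**Is teal finished at 2.0 d, though?** Dawn's substrate fell to half in 4.00 h. If that time stretches inversely with the catalyst concentration, teal's half-life is 10.9 h. The time asked then holds 4.39 half-lives and leaves 4.77% of teal's substrate, so my end share for teal runs slightly ahead of that moment.

The forecast reads red > grey > amber > teal at 2.0 d and grey > red > amber > teal at 2.5 h. It puts red at 87% (82% to 92%) and teal at 60% (46% to 67%), on the grounds that “a catalysed step competes with a roughly second-order loss, so dilution helps”. On red it stands beside my figure, and on teal my figure is lower.

The flasks give red > grey > amber > teal at 2.0 d and grey > red > amber > teal at 2.5 h, with red at 89.4% and teal at 57.7%. The forecast held on all four counts.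

    catalyst intermediate B ⇌ free catalyst + target (K = 0.310 M, k = 200 h⁻¹)
    substrate + free catalyst ⇌ catalyst intermediate A (K = 29.0 M⁻¹, k = 5600 M⁻¹ h⁻¹)
    catalyst intermediate A → catalyst intermediate B (k = 460 h⁻¹)
    2 substrate → self-condensation product (k = 0.930 M⁻¹ h⁻¹)

Red's rest of the charge is self-condensation product, 10.6% counted as the substrate it holds. Without that loss red goes from 89.4% to >99.9%. Red's end odds are therefore 8.39, above the 6.38 carried from noon. Scaled down to a flask like red with 0.075 mol% of free catalyst, they become 2.10, a share of 67.7%. That flask stands at 68.6% target, with 1.65% substrate left.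

(The data are simulated with made-up constants; noise was put on by code.)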